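**Retrosynthetic overview**

1. The (E)-2-alkyl-2-enal is the self-aldol condensation product of two molecules of one aldehyde, 12-[(2R,5S,6S)-5-hydroxy-6-methylpiperidin-2-yl]dodecanal, so both (identical) piperidine rings are made once, on the monomer; the dimerization is the last step and forms no ring.
2. Each piperidine is closed at N–C2: C2 carries only a methyl group and lies between the ring nitrogen and the oxygen-bearing C3, five atoms from the amine on C6, so C2 and its methyl are taken back to a terminal alkyne on the C3 carbinol; 6-exo-dig hydroamination, then hydrogenation anti to the C3–O group (cis to H-6), gives the all-cis ring.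
3. The acyclic amino alkyne maps onto L-pyroglutamic acid: its stereocentre becomes C6, the ring CH2CH2 becomes C5–C4, the lactam carbonyl becomes carbinol C3 (acetylide opening of the N-Boc lactam, then Noyori transfer hydrogenation), and the exocyclic carbon becomes the first chain carbon.
4. The chain with the masked aldehyde is attached first, by copper-catalysed coupling of pyroglutaminol tosylate with an 11-carbon Grignard reagent; ring order: pyrrolidinone (bought, opened in step 5), then both piperidine rings (step 9, on the monomer).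

Key step: step 9

Remark: both piperidine rings are the same (2S,3S,6R) unit. The (S,S)-configured ruthenium catalyst is assumed to give the (3S)-propargylic alcohol, as with other alkynyl ketones; the (R,R)-catalyst would be used if the sense proved opposite.

**Route**

Step 1
Reactants: 1 11-bromoundecan-1-ol
Product: 2 11-bromoundecanal
Conditions: TEMPO (10 mol %), PhI(OAc)2 (1.1 equiv), CH2Cl2, rt
Reagents that add atoms: none
Why: TEMPO/PhI(OAc)2 oxidation (oxoammonium catalysis) should take the primary alcohol to the aldehyde without over-oxidation and leave the primary bromide untouched.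

Step 2
Reactants: 2 11-bromoundecanal
Product: 3 11-bromo-1,1-dimethoxyundecane
Conditions: HC(OMe)3 (3 equiv), TsOH·H2O (2 mol %), MeOH, rt
Reagents that add atoms: trimethyl orthoformate, COC(OC)OC; methanol, CO
Why: Acid-catalysed acetalization with the orthoformate as water scavenger masks the future enal carbon in a form that should survive Grignard, acetylide and hydrogenation conditions.

Step 3
Reactants: 3 11-bromo-1,1-dimethoxyundecane; 4 [(2S)-5-oxopyrrolidin-2-yl]methyl 4-methylbenzenesulfonate
Product: 6 (5R)-5-(12,12-dimethoxydodecyl)pyrrolidin-2-one, via Grignard reagent 5 (not isolated)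
Conditions: 3, Mg, THF, 40 °C; separately 4, i-PrMgCl (1.0 equiv), THF, −40 °C; then 5 (1.6 equiv), Li2CuCl4 (5 mol %), −40 °C → rt; aqueous work-up
Reagents that add atoms: none
Why: Copper-catalysed Grignard–alkyl tosylate cross-coupling (Kochi-type sp3–sp3 coupling) on the N-magnesiated lactam should join the chain at the exocyclic CH2 without touching the stereocentre, which is bought with L-pyroglutamic acid and becomes C6 of each piperidine (the descriptor changes from S to R only through the priority switch).

Step 4
Reactants: 6 (5R)-5-(12,12-dimethoxydodecyl)pyrrolidin-2-one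
Product: 7 tert-butyl (2R)-2-(12,12-dimethoxydodecyl)-5-oxopyrrolidine-1-carboxylate
Conditions: Boc2O (1.3 equiv), DMAP (10 mol %), MeCN, rt
Reagents that add atoms: di-tert-butyl dicarbonate, CC(C)(C)OC(=O)OC(=O)OC(C)(C)C
Why: DMAP-catalysed N-acylation should give the imide-like N-Boc lactam, whose ring carbonyl is activated for nucleophilic ring opening.

Step 5
Reactants: 7 tert-butyl (2R)-2-(12,12-dimethoxydodecyl)-5-oxopyrrolidine-1-carboxylate
Product: 8 tert-butyl N-[(6R)-18,18-dimethoxy-3-oxo-1-(trimethylsilyl)octadec-1-yn-6-yl]carbamate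
Conditions: ethynyltrimethylsilane (1.2 equiv), n-BuLi (1.15 equiv), THF, −78 °C; then 7, −78 °C; AcOH quench at −78 °C
Reagents that add atoms: lithium (trimethylsilyl)acetylide, [Li]C#C[Si](C)(C)C (made in the flask from ethynyltrimethylsilane, C#C[Si](C)(C)C, and n-BuLi)
Why: Nucleophilic ring opening of an N-Boc lactam by a lithium acetylide (addition to the ring carbonyl, collapse with loss of the carbamate anion) should give the acyclic ynone, in which the former lactam carbonyl is C3 and the alkyne carbons are C2 and the future methyl group.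

Step 6
Reactants: 8 tert-butyl N-[(6R)-18,18-dimethoxy-3-oxo-1-(trimethylsilyl)octadec-1-yn-6-yl]carbamate
Product: 9 tert-butyl N-[(3S,6R)-3-hydroxy-18,18-dimethoxy-1-(trimethylsilyl)octadec-1-yn-6-yl]carbamate
Conditions: RuCl[(S,S)-TsDPEN](p-cymene) (2 mol %), KOH (2 mol %), i-PrOH (0.1 M), rt
Reagents that add atoms: none
Why: Noyori asymmetric transfer hydrogenation of an alkynyl ketone, in which the (S,S)-catalyst should deliver hydride to one face under catalyst control (the alkyne taking the place of the aryl group in the outer-sphere transition state) and so set the (3S) carbinol irrespective of the remote C6 centre.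

Step 7
Reactants: 9 tert-butyl N-[(3S,6R)-3-hydroxy-18,18-dimethoxy-1-(trimethylsilyl)octadec-1-yn-6-yl]carbamate
Product: 10 tert-butyl N-[(3S,6R)-3-(benzyloxy)-18,18-dimethoxy-1-(trimethylsilyl)octadec-1-yn-6-yl]carbamate
Conditions: 2-benzyloxy-1-methylpyridinium triflate (2 equiv), MgO (2 equiv), PhCF3, 85 °C
Reagents that add atoms: 2-benzyloxy-1-methylpyridinium trifluoromethanesulfonate, C[n+]1ccccc1OCc1ccccc1.[O-]S(=O)(=O)C(F)(F)F
Why: Neutral O-benzylation by thermal benzyl transfer from the 2-benzyloxypyridinium salt (MgO as acid scavenger) should etherify the secondary alcohol without touching the carbamate N–H, the silyl alkyne or the acetal, and the ether blocks isomerization of an α-hydroxy imine to an amino ketone in the key step.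

Step 8
Reactants: 10 tert-butyl N-[(3S,6R)-3-(benzyloxy)-18,18-dimethoxy-1-(trimethylsilyl)octadec-1-yn-6-yl]carbamate
Product: 12 (3S,6R)-3-(benzyloxy)-18,18-dimethoxyoctadec-1-yn-6-amine, via terminal alkyne carbamate 11 (not isolated)
Conditions: K2CO3 (0.3 equiv), MeOH, rt; then 3 M HCl in MeOH, 0 °C → rt; poured into cold aq. Na2CO3
Reagents that add atoms: none
Why: Carbonate-catalysed methanolysis of the alkynyl–silicon bond, then acidolysis of the Boc group in anhydrous methanol (where the dimethyl acetal only exchanges with itself), should release the terminal alkyne and the primary amine while the benzyl ether stays.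

Step 9
Reactants: 12 (3S,6R)-3-(benzyloxy)-18,18-dimethoxyoctadec-1-yn-6-amine
Product: 14 (2S,3S,6R)-6-(12,12-dimethoxydodecyl)-2-methylpiperidin-3-ol, via cyclic imine 13 (not isolated)
Conditions: NaAuCl4·2H2O (5 mol %), MeCN, 70 °C; concentrate; then H2 (3 atm), Pd(OH)2/C, MeOH, AcOH (3 equiv), rt; aq. K2CO3 work-up
Reagents that add atoms: none
Why: Trivalent gold activates the terminal alkyne for anti attack of the primary amine at the internal carbon, protodeauration gives the 2-methylenepiperidine and tautomerization the endocyclic ketimine 13, which is then hydrogenated over Pd(OH)2/C with hydrogenolysis of the benzyl ether. The closest known reaction type is the gold- or palladium-catalysed cycloisomerization of 5-alkynylamines to 6-alkyl-2,3,4,5-tetrahydropyridines followed by cis-selective hydrogenation to 2,6-cis-dialkylpiperidines. The piperidine ring closes in the 6-exo-dig mode through the N–C2 bond, and the terminal alkyne carbon becomes the C2 methyl group. The new stereocentre C2 is set by substrate control: in the half-chair of 13 the C6 chain is pseudo-equatorial and the C3 benzyloxy group pseudo-axial (allylic strain with the C2 methyl), so hydrogen should add from the face opposite the benzyloxy group, cis to H-6, and give the all-cis (2S,3S,6R) ring. The step needs Markovnikov regioselectivity (6-exo over 7-endo, secured by the terminal alkyne), retention of configuration at C3 (secured by the ether, which cannot isomerize to an amino ketone, and by prompt reduction) and survival of the acetal (basic amine medium, then methanol as solvent).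

Step 10
Reactants: 14 (2S,3S,6R)-6-(12,12-dimethoxydodecyl)-2-methylpiperidin-3-ol (two molecules)
Product: 16 (2E)-2-{10-[(2R,5S,6S)-5-hydroxy-6-methylpiperidin-2-yl]decyl}-14-[(2R,5S,6S)-5-hydroxy-6-methylpiperidin-2-yl]tetradec-2-enal, via amino aldehyde hydrochloride 15 (not isolated)
Conditions: 2 M aq. HCl–THF (1:1), rt; concentrate; then pyrrolidine (0.3 equiv), AcOH (0.6 equiv), i-PrOH (0.5 M), 50 °C; aq. K2CO3 work-up
Reagents that add atoms: water, O
Why: Aqueous acid should unmask the aldehyde while the ring nitrogen is protonated, and pyrrolidinium acetate should then promote the enamine-mediated self-aldol condensation (aldol addition and dehydration) of two identical aldehydes to the thermodynamically preferred (E)-2-alkyl-2-enal, the hindered and largely protonated 2,6-disubstituted ring nitrogen not competing.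

**Compound list**

1 | 11-bromoundecan-1-ol | OCCCCCCCCCCCBr | starting material
2 | 11-bromoundecanal | O=CCCCCCCCCCCBr | intermediate
3 | 11-bromo-1,1-dimethoxyundecane | COC(OC)CCCCCCCCCCBr | intermediate
4 | [(2S)-5-oxopyrrolidin-2-yl]methyl 4-methylbenzenesulfonate | Cc1ccc(cc1)S(=O)(=O)OC[C@@H]1CCC(=O)N1 | starting material
5 | (11,11-dimethoxyundecyl)magnesium bromide | COC(OC)CCCCCCCCCC[Mg]Br | intermediate
6 | (5R)-5-(12,12-dimethoxydodecyl)pyrrolidin-2-one | COC(OC)CCCCCCCCCCC[C@@H]1CCC(=O)N1 | intermediate
7 | tert-butyl (2R)-2-(12,12-dimethoxydodecyl)-5-oxopyrrolidine-1-carboxylate | COC(OC)CCCCCCCCCCC[C@@H]1CCC(=O)N1C(=O)OC(C)(C)C | intermediate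
8 | tert-butyl N-[(6R)-18,18-dimethoxy-3-oxo-1-(trimethylsilyl)octadec-1-yn-6-yl]carbamate | COC(OC)CCCCCCCCCCC[C@H](CCC(=O)C#C[Si](C)(C)C)NC(=O)OC(C)(C)C | intermediate
9 | tert-butyl N-[(3S,6R)-3-hydroxy-18,18-dimethoxy-1-(trimethylsilyl)octadec-1-yn-6-yl]carbamate | COC(OC)CCCCCCCCCCC[C@H](CC[C@H](O)C#C[Si](C)(C)C)NC(=O)OC(C)(C)C | intermediate
10 | tert-butyl N-[(3S,6R)-3-(benzyloxy)-18,18-dimethoxy-1-(trimethylsilyl)octadec-1-yn-6-yl]carbamate | COC(OC)CCCCCCCCCCC[C@H](CC[C@H](OCc1ccccc1)C#C[Si](C)(C)C)NC(=O)OC(C)(C)C | intermediate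
11 | tert-butyl N-[(3S,6R)-3-(benzyloxy)-18,18-dimethoxyoctadec-1-yn-6-yl]carbamate | COC(OC)CCCCCCCCCCC[C@H](CC[C@H](OCc1ccccc1)C#C)NC(=O)OC(C)(C)C | intermediate
12 | (3S,6R)-3-(benzyloxy)-18,18-dimethoxyoctadec-1-yn-6-amine | COC(OC)CCCCCCCCCCC[C@H](CC[C@H](OCc1ccccc1)C#C)N | intermediate
13 | (2R,5S)-5-(benzyloxy)-2-(12,12-dimethoxydodecyl)-6-methyl-2,3,4,5-tetrahydropyridine | COC(OC)CCCCCCCCCCC[C@@H]1CC[C@H](OCc2ccccc2)C(C)=N1 | intermediate
14 | (2S,3S,6R)-6-(12,12-dimethoxydodecyl)-2-methylpiperidin-3-ol | COC(OC)CCCCCCCCCCC[C@@H]1CC[C@H](O)[C@H](C)N1 | intermediate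
15 | 12-[(2R,5S,6S)-5-hydroxy-6-methylpiperidin-2-yl]dodecanal hydrochloride | O=CCCCCCCCCCCC[C@@H]1CC[C@H](O)[C@H](C)N1.Cl | intermediate
16 | (2E)-2-{10-[(2R,5S,6S)-5-hydroxy-6-methylpiperidin-2-yl]decyl}-14-[(2R,5S,6S)-5-hydroxy-6-methylpiperidin-2-yl]tetradec-2-enal | C[C@@H]1N[C@H](CCCCCCCCCCC/C=C(/C=O)CCCCCCCCCC[C@@H]2CC[C@H](O)[C@H](C)N2)CC[C@@H]1O | target

**Summary**

Total step count: 10.
Longest linear sequence: 10 steps (1 to 16; tosylate 4 enters in step 3).

**Steps most likely to fail**

Step 9. The basic primary amine may slow or stop the gold-catalysed cyclization. While the ketimine waits for hydrogen it may tautomerize to the enamine and lose configuration at the benzyloxy-bearing carbon, and hydrogenolysis of the hindered ether may stall. The fallback sets out from 10 and returns at 14. Compound 10 would be desilylated alone (K2CO3, MeOH) to the terminal alkyne carbamate 11, isolated this time, and hydrated in the Markovnikov sense ((Ph3P)AuNTf2 cat., MeOH–H2O) to the methyl ketone tert-butyl N-[(3S,6R)-3-(benzyloxy)-18,18-dimethoxy-2-oxooctadecan-6-yl]carbamate F1. HCl in MeOH would give the amino ketone (3S,6R)-6-amino-3-(benzyloxy)-18,18-dimethoxyoctadecan-2-one hydrochloride F2. Hydrogenation of this salt over Pd(OH)2/C in MeOH with NaOAc would free the amine under hydrogen, so that carbonyl condensation to imine 13 (the same N–C2 bond, now by intramolecular reductive amination) is followed at once by reduction and debenzylation to 14.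

Step 10. With the ring nitrogen unprotected, iminium and enamine formation between amine and aldehyde may lead to oligomers, or the condensation may stop at the aldol adduct or run on to trimers. The fallback sets out from 14 and returns at 16. Boc2O (MeOH, 50 °C) should give tert-butyl (2S,3S,6R)-6-(12,12-dimethoxydodecyl)-3-hydroxy-2-methylpiperidine-1-carboxylate F3. Mild hydrolysis (PPTS, acetone–H2O, 50 °C) should give tert-butyl (2S,3S,6R)-3-hydroxy-2-methyl-6-(12-oxododecyl)piperidine-1-carboxylate F4. Self-aldol condensation of this neutral aldehyde (pyrrolidine and benzoic acid, 20 mol % each, CH2Cl2, rt) should give the bis(N-Boc) derivative of 16 F5, and TFA in CH2Cl2 followed by aq. NaHCO3 should release 16.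

Step 5. The tetrahedral adduct may collapse in the flask and the released ynone take up a second acetylide, or the acetylide may attack the carbamate carbonyl and return lactam 6. The fallback sets out from 7 and returns at 8. LiOH in THF–H2O should open the N-Boc lactam to (4R)-4-[(tert-butoxycarbonyl)amino]-16,16-dimethoxyhexadecanoic acid F6. Amide coupling (EDC·HCl, HOBt, MeNHOMe·HCl, i-Pr2NEt, CH2Cl2) should give the Weinreb amide tert-butyl N-[(4R)-16,16-dimethoxy-1-[methoxy(methyl)amino]-1-oxohexadecan-4-yl]carbamate F7. Lithium (trimethylsilyl)acetylide (2.2 equiv, THF, −78 → 0 °C) should then give 8 after quench, the chelated tetrahedral intermediate preventing over-addition.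

**Further compounds**

F1 | step 9 | tert-butyl N-[(3S,6R)-3-(benzyloxy)-18,18-dimethoxy-2-oxooctadecan-6-yl]carbamate | COC(OC)CCCCCCCCCCC[C@H](CC[C@H](OCc1ccccc1)C(C)=O)NC(=O)OC(C)(C)C
F2 | step 9 | (3S,6R)-6-amino-3-(benzyloxy)-18,18-dimethoxyoctadecan-2-one hydrochloride | COC(OC)CCCCCCCCCCC[C@H](CC[C@H](OCc1ccccc1)C(C)=O)N.Cl
F3 | step 10 | tert-butyl (2S,3S,6R)-6-(12,12-dimethoxydodecyl)-3-hydroxy-2-methylpiperidine-1-carboxylate | COC(OC)CCCCCCCCCCC[C@@H]1CC[C@H](O)[C@H](C)N1C(=O)OC(C)(C)C
F4 | step 10 | tert-butyl (2S,3S,6R)-3-hydroxy-2-methyl-6-(12-oxododecyl)piperidine-1-carboxylate | O=CCCCCCCCCCCC[C@@H]1CC[C@H](O)[C@H](C)N1C(=O)OC(C)(C)C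
F5 | step 10 | bis(N-Boc) derivative of 16 (both ring nitrogens as tert-butyl carbamates) | C[C@@H]1N(C(=O)OC(C)(C)C)[C@H](CCCCCCCCCCC/C=C(/C=O)CCCCCCCCCC[C@@H]2CC[C@H](O)[C@H](C)N2C(=O)OC(C)(C)C)CC[C@@H]1O
F6 | step 5 | (4R)-4-[(tert-butoxycarbonyl)amino]-16,16-dimethoxyhexadecanoic acid | COC(OC)CCCCCCCCCCC[C@H](CCC(=O)O)NC(=O)OC(C)(C)C
F7 | step 5 | tert-butyl N-[(4R)-16,16-dimethoxy-1-[methoxy(methyl)amino]-1-oxohexadecan-4-yl]carbamate | COC(OC)CCCCCCCCCCC[C@H](CCC(=O)N(C)OC)NC(=O)OC(C)(C)C
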